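**Retrosynthetic overview**
1. The last C–C bond is the interflavan bond C4 (upper ring C)–C6 (lower ring A), made by a 4β-selective Friedel–Crafts alkylation. The upper flavan (rings A, C and B with C2 and C3) comes intact from (−)-epigallocatechin; its five phenols are benzylated and the gallate is attached at O3 as its tribenzyl ether. Both partners carry a C8 bromine, so C6 is the only ring A site left open.
2. Lower ring C is closed in one operation from aldehyde 7 (C2, O1, ring B) and enol silane 6 (C3, C4, ring A). Aldol addition makes C2–C3, the new alkoxide displaces fluoride at C8a to make O1–C8a, and that fluoride starts the next aldol.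
3. Enabling feature: C4 of the lower unit is a benzylic CH2 on C4a, ortho to C8a of ring A, and O5 and O7 are meta to C8a. With C4 carried as a ketone, C3 is an enolate carbon, C8a–F is a vinylogous acyl fluoride (6 is a benzo-fused Danishefsky-type diene), and C3 can equilibrate to the 2,3-trans arrangement.
4. Ring order: lower ring A bought as 1,3,5-trifluorobenzene → lower ring C (step 4) → C4 deoxygenation and C8 bromination → union with the epigallocatechin-derived rings → hydrogenolysis of fourteen benzyl ethers and two C–Br bonds.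

Key step: step 4

Assumption: the target is read as epigallocatechin 3-O-gallate-(4β→6)-gallocatechin (upper unit 2R,3R,4S; lower unit 2R,3S); compounds 1, 3, 7, 15 and 17 are purchased.

**Route**

Step 1
Reactants: 1 1,3,5-trifluorobenzene
Product: 2 1,3-bis(benzyloxy)-5-fluorobenzene
Conditions: BnOH (2.1 equiv), NaH (2.2 equiv), NMP, 0 °C then 90 °C (sealed vessel)
Reagents that add atoms: benzyl alcohol, OCc1ccccc1
Why: Two successive SNAr displacements of fluoride by benzyloxide, each activated by the remaining meta fluorines; the third displacement is slowed by the two ether donors, so the stoichiometry should stop the reaction at the monofluoride.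

Step 2
Reactants: 2 1,3-bis(benzyloxy)-5-fluorobenzene; 3 2-(benzyloxy)-N-methoxy-N-methylacetamide
Product: 5 2-(benzyloxy)-1-[2,4-bis(benzyloxy)-6-fluorophenyl]ethan-1-one, via aryllithium 4 (not isolated)
Conditions: n-BuLi (1.05 equiv), THF, −78 °C; then 3, −78 °C; quench with 1 M HCl at −78 °C
Reagents that add atoms: none
Why: Directed ortho-metalation at the C–H flanked by fluorine and a benzyloxy group (the most acidic site, two equivalent positions) followed by Weinreb ketone synthesis, the chelated tetrahedral intermediate preventing over-addition and the low temperature preventing loss of LiF from 4 to an aryne.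

Step 3
Reactants: 5 2-(benzyloxy)-1-[2,4-bis(benzyloxy)-6-fluorophenyl]ethan-1-one
Product: 6 (Z)-{[2-(benzyloxy)-1-[2,4-bis(benzyloxy)-6-fluorophenyl]ethenyl]oxy}trimethylsilane
Conditions: TMSOTf (1.3 equiv), Et3N (1.6 equiv), CH2Cl2, 0 °C; pentane extraction, used crude under argon
Reagents that add atoms: trimethylsilyl trifluoromethanesulfonate, C[Si](C)(C)OS(=O)(=O)C(F)(F)F
Why: Soft enolisation and O-silylation of an α-alkoxy aryl ketone, expected to give the Z enol silane (least allylic strain against the twisted aryl group); the geometry is not critical because C3 is equilibrated in step 4.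

Step 4
Reactants: 6 (Z)-enol silane of ketone 5; 7 3,4,5-tris(benzyloxy)benzaldehyde
Product: 11 (2R,3R)-3,5,7-tris(benzyloxy)-2-[3,4,5-tris(benzyloxy)phenyl]chroman-4-one, via ammonium enolate 8 (not isolated), via ammonium aldolate 9 (not isolated), via cis-chromanone 10 (not isolated)
Conditions: O(9)-allyl-N-(9-anthracenylmethyl)cinchoninium or -cinchonidinium hydrogen difluoride (10 mol%, the pseudoenantiomer that gives the 2R chromanone), 7 (1.1 equiv), anhydrous THF, −60 → 0 °C; then DBU (0.2 equiv), 23 °C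
Reagents that add atoms: none
Why: Proposed new method: fluoride from the catalyst desilylates 6 to the ion-paired enolate 8, C3 of 8 adds to the carbonyl carbon of 7 (C2–C3) to give aldolate 9, the alkoxide O1 of 9 closes ring C by addition–elimination at C8a (O1–C8a), and the fluoride expelled there, now paired with the chiral cation, desilylates the next molecule of 6, so that Me3SiF is the only stoichiometric by-product and no achiral cation is present at any time. The closest known reaction types are the Mukaiyama aldol addition of aryl ketone enol silanes to aromatic aldehydes under chiral quaternary ammonium fluoride catalysis, the aldol/cyclisation of Danishefsky-type dienes to dihydropyranones, and the intramolecular SNAr of β-oxido 2-fluoroaryl ketones to chroman-4-ones; what is new is their coupling through the leaving group. Ring C closes by a formal 6-endo-trig attack of O1 on the vinylogous acyl fluoride C8a=C4a–C4=O, through a Meisenheimer anion delocalised onto the C4 carbonyl, which the meta benzyloxy groups at C5 and C7 do not oppose. C2 is controlled by the cinchona-derived cation, which has to cover the Re face of 7 in the contact ion pair so that C3 adds to the Si face (R at C2; should retro-aldol outrun closure, the same cation selects in the irreversible SNAr step), both pseudoenantiomers being at hand. C3 is controlled thermodynamically: whichever aldol diastereomer closes, the 2,3-cis chromanone 10 epimerises α to the ketone (fluoride, then DBU) to the diequatorial 2,3-trans isomer 11, while C2 stays fixed because ring opening by β-elimination is stereoelectronically poor (the C2–O1 bond lies near the nodal plane of the ring enolate). The step needs O1 and not O3 to attack C8a and closure to outrun dehydration and intermolecular arylation: O3 is benzylated, ring A carries a single fluorine, and the six-membered closure is intramolecular.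

Step 5
Reactants: 11 (2R,3R)-3,5,7-tris(benzyloxy)-2-[3,4,5-tris(benzyloxy)phenyl]chroman-4-one
Product: 12 (2R,3S)-3,5,7-tris(benzyloxy)-2-[3,4,5-tris(benzyloxy)phenyl]chroman-4-ol (C4 epimers)
Conditions: NaBH4 (1.5 equiv), THF/MeOH 4:1, 0 °C
Reagents that add atoms: none
Why: Borohydride reduction of the aryl ketone; the C4 configuration is irrelevant because C4 becomes CH2 in step 6, and C2 and C3 are not touched.

Step 6
Reactants: 12 (2R,3S)-3,5,7-tris(benzyloxy)-2-[3,4,5-tris(benzyloxy)phenyl]chroman-4-ol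
Product: 13 (2R,3S)-3,5,7-tris(benzyloxy)-2-[3,4,5-tris(benzyloxy)phenyl]chromane (hexa-O-benzyl-(+)-gallocatechin)
Conditions: Et3SiH (5 equiv), TFA (3 equiv), CH2Cl2 (0.02 M), −40 → 0 °C
Reagents that add atoms: none
Why: Ionic hydrogenation (benzylic deoxygenation): the C4 hydroxyl ionises with help from O1, O5 and O7 and the silane delivers hydride, excess silane and dilution keeping hydride capture ahead of Friedel–Crafts self-condensation.

Step 7
Reactants: 13 hexa-O-benzyl-(+)-gallocatechin
Product: 14 (2R,3S)-8-bromo-3,5,7-tris(benzyloxy)-2-[3,4,5-tris(benzyloxy)phenyl]chromane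
Conditions: NBS (1.05 equiv), CH2Cl2, −40 → 0 °C
Reagents that add atoms: N-bromosuccinimide, O=C1CCC(=O)N1Br
Why: Electrophilic aromatic bromination at C8 of ring A, the most reactive and least hindered position of 5,7-bis(benzyloxy)flavans (between O1 and one benzyloxy group), which leaves C6 as the only ring A nucleophilic site.

Step 8
Reactants: 15 (−)-epigallocatechin
Product: 16 (2R,3R)-5,7-bis(benzyloxy)-2-[3,4,5-tris(benzyloxy)phenyl]chroman-3-ol (penta-O-benzyl-epigallocatechin)
Conditions: BnBr (5.5 equiv), K2CO3 (6 equiv), degassed DMF, −10 → 23 °C, argon, dark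
Reagents that add atoms: benzyl bromide, BrCc1ccccc1
Why: Williamson etherification of the five phenols under a mild carbonate base, which does not deprotonate the secondary C3 alcohol; exclusion of oxygen protects the pyrogallol ring, and the low temperature should limit C-benzylation of ring A and epimerisation at C2.

Step 9
Reactants: 16 penta-O-benzyl-epigallocatechin; 17 3,4,5-tris(benzyloxy)benzoic acid
Product: 18 (2R,3R)-5,7-bis(benzyloxy)-2-[3,4,5-tris(benzyloxy)phenyl]chroman-3-yl 3,4,5-tris(benzyloxy)benzoate (octa-O-benzyl-EGCG)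
Conditions: DCC (1.5 equiv), DMAP (0.3 equiv), 17 (1.3 equiv), CH2Cl2, 0 → 23 °C
Reagents that add atoms: none
Why: Steglich esterification of the axial C3 hydroxyl through the acylpyridinium ion of the tribenzylgalloyl group; the reaction takes place at oxygen, so C2 and C3 keep their configuration.

Step 10
Reactants: 18 octa-O-benzyl-EGCG
Product: 19 8-bromo-octa-O-benzyl-EGCG
Conditions: NBS (1.0 equiv), CH2Cl2, −40 → 0 °C
Reagents that add atoms: N-bromosuccinimide, O=C1CCC(=O)N1Br
Why: Electrophilic aromatic bromination at C8 as in step 7, which removes the most nucleophilic position of the future electrophile so that it cannot alkylate itself there.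

Step 11
Reactants: 19 8-bromo-octa-O-benzyl-EGCG
Product: 20 (2R,3R,4S)-8-bromo-4-(2-ethoxyethoxy) derivative of 19 (4β-alkoxy)
Conditions: DDQ (2.0 equiv), 2-ethoxyethanol (10 equiv), CH2Cl2, 23 °C
Reagents that add atoms: 2-ethoxyethanol, CCOCCO
Why: Oxidative benzylic C–H etherification: DDQ abstracts hydride from C4 (stabilised by O1, O5, O7) and the alcohol adds from the β face, trans to the 3-O-galloyl group on the α face.

Step 12
Reactants: 14 8-bromo-hexa-O-benzyl-gallocatechin (2.5 equiv); 20 4β-(2-ethoxyethoxy) electrophile (1 equiv)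
Product: 21 tetradeca-O-benzyl-8,8'-dibromo-epigallocatechin 3-O-gallate-(4β→6)-gallocatechin
Conditions: TMSOTf (0.5 equiv), 4 Å molecular sieves, CH2Cl2, −78 → −30 °C, slow addition of 20 to 14; Et3N quench; unreacted 14 recovered
Reagents that add atoms: none
Why: Lewis acid-promoted Friedel–Crafts alkylation: ionisation at C4 of 20 is assisted by the α-face 3-O-galloyl carbonyl, so C6 of 14 (C8 blocked) should attack from the β face to give the 3,4-trans (4β) bond, the excess of 14 and slow addition favouring cross-coupling over attack at C6 of 20 or 21.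

Step 13
Reactants: 21 protected dimer
Product: 22 epigallocatechin 3-O-gallate-(4β→6)-gallocatechin (target)
Conditions: H2 (1 atm), Pd(OH)2/C, Et3N (2.2 equiv), THF/MeOH/H2O 20:20:1, 23 °C; filtration under argon, lyophilisation
Reagents that add atoms: none
Why: Catalytic hydrogenolysis of the fourteen benzyl ethers and both aryl C–Br bonds, with Et3N taking up HBr so that the acid-labile interflavan bond and the stereocentres are not disturbed.

**Compound list**
1 | 1,3,5-trifluorobenzene | Fc1cc(F)cc(F)c1 | starting material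
2 | 1,3-bis(benzyloxy)-5-fluorobenzene | Fc1cc(OCc2ccccc2)cc(OCc2ccccc2)c1 | intermediate
3 | 2-(benzyloxy)-N-methoxy-N-methylacetamide | CON(C)C(=O)COCc1ccccc1 | starting material
4 | [2,4-bis(benzyloxy)-6-fluorophenyl]lithium | [Li]c1c(F)cc(OCc2ccccc2)cc1OCc1ccccc1 | intermediate (not isolated)
5 | 2-(benzyloxy)-1-[2,4-bis(benzyloxy)-6-fluorophenyl]ethan-1-one | O=C(COCc1ccccc1)c1c(F)cc(OCc2ccccc2)cc1OCc1ccccc1 | intermediate
6 | (Z)-{[2-(benzyloxy)-1-[2,4-bis(benzyloxy)-6-fluorophenyl]ethenyl]oxy}trimethylsilane | C[Si](C)(C)O/C(=C\OCc1ccccc1)c1c(F)cc(OCc2ccccc2)cc1OCc1ccccc1 | intermediate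
7 | 3,4,5-tris(benzyloxy)benzaldehyde | O=Cc1cc(OCc2ccccc2)c(OCc2ccccc2)c(OCc2ccccc2)c1 | starting material
8 | (Z)-enolate of 5, ion-paired with the catalyst cation (anion shown) | [O-]/C(=C\OCc1ccccc1)c1c(F)cc(OCc2ccccc2)cc1OCc1ccccc1 | intermediate (not isolated)
9 | (3R)-2-(benzyloxy)-1-[2,4-bis(benzyloxy)-6-fluorophenyl]-3-oxido-3-[3,4,5-tris(benzyloxy)phenyl]propan-1-one, C2 epimers, ion-paired with the catalyst cation (anion shown) | [O-][C@H](c1cc(OCc2ccccc2)c(OCc2ccccc2)c(OCc2ccccc2)c1)C(OCc1ccccc1)C(=O)c1c(F)cc(OCc2ccccc2)cc1OCc1ccccc1 | intermediate (not isolated)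
10 | (2R,3S)-3,5,7-tris(benzyloxy)-2-[3,4,5-tris(benzyloxy)phenyl]chroman-4-one (2,3-cis) | O=C1[C@@H](OCc2ccccc2)[C@@H](c2cc(OCc3ccccc3)c(OCc3ccccc3)c(OCc3ccccc3)c2)Oc2cc(OCc3ccccc3)cc(OCc3ccccc3)c12 | intermediate (not isolated)
11 | (2R,3R)-3,5,7-tris(benzyloxy)-2-[3,4,5-tris(benzyloxy)phenyl]chroman-4-one (2,3-trans) | O=C1[C@H](OCc2ccccc2)[C@@H](c2cc(OCc3ccccc3)c(OCc3ccccc3)c(OCc3ccccc3)c2)Oc2cc(OCc3ccccc3)cc(OCc3ccccc3)c12 | intermediate
12 | (2R,3S)-3,5,7-tris(benzyloxy)-2-[3,4,5-tris(benzyloxy)phenyl]chroman-4-ol, C4 epimers | OC1[C@H](OCc2ccccc2)[C@@H](c2cc(OCc3ccccc3)c(OCc3ccccc3)c(OCc3ccccc3)c2)Oc2cc(OCc3ccccc3)cc(OCc3ccccc3)c12 | intermediate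
13 | (2R,3S)-3,5,7-tris(benzyloxy)-2-[3,4,5-tris(benzyloxy)phenyl]chromane | C1[C@H](OCc2ccccc2)[C@@H](c2cc(OCc3ccccc3)c(OCc3ccccc3)c(OCc3ccccc3)c2)Oc2cc(OCc3ccccc3)cc(OCc3ccccc3)c12 | intermediate
14 | (2R,3S)-8-bromo-3,5,7-tris(benzyloxy)-2-[3,4,5-tris(benzyloxy)phenyl]chromane | C1[C@H](OCc2ccccc2)[C@@H](c2cc(OCc3ccccc3)c(OCc3ccccc3)c(OCc3ccccc3)c2)Oc2c(Br)c(OCc3ccccc3)cc(OCc3ccccc3)c12 | intermediate
15 | (−)-epigallocatechin (2R,3R) | O[C@@H]1Cc2c(O)cc(O)cc2O[C@@H]1c1cc(O)c(O)c(O)c1 | starting material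
16 | penta-O-benzyl-epigallocatechin (2R,3R) | O[C@@H]1Cc2c(OCc3ccccc3)cc(OCc3ccccc3)cc2O[C@@H]1c1cc(OCc2ccccc2)c(OCc2ccccc2)c(OCc2ccccc2)c1 | intermediate
17 | 3,4,5-tris(benzyloxy)benzoic acid | OC(=O)c1cc(OCc2ccccc2)c(OCc2ccccc2)c(OCc2ccccc2)c1 | starting material
18 | octa-O-benzyl-EGCG (2R,3R) | O=C(O[C@@H]1Cc2c(OCc3ccccc3)cc(OCc3ccccc3)cc2O[C@@H]1c1cc(OCc2ccccc2)c(OCc2ccccc2)c(OCc2ccccc2)c1)c1cc(OCc2ccccc2)c(OCc2ccccc2)c(OCc2ccccc2)c1 | intermediate
19 | 8-bromo-octa-O-benzyl-EGCG (2R,3R) | O=C(O[C@@H]1Cc2c(OCc3ccccc3)cc(OCc3ccccc3)c(Br)c2O[C@@H]1c1cc(OCc2ccccc2)c(OCc2ccccc2)c(OCc2ccccc2)c1)c1cc(OCc2ccccc2)c(OCc2ccccc2)c(OCc2ccccc2)c1 | intermediate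
20 | 8-bromo-4β-(2-ethoxyethoxy)-octa-O-benzyl-EGCG (2R,3R,4S) | O=C(O[C@@H]1[C@@H](OCCOCC)c2c(OCc3ccccc3)cc(OCc3ccccc3)c(Br)c2O[C@@H]1c1cc(OCc2ccccc2)c(OCc2ccccc2)c(OCc2ccccc2)c1)c1cc(OCc2ccccc2)c(OCc2ccccc2)c(OCc2ccccc2)c1 | intermediate
21 | tetradeca-O-benzyl-8,8'-dibromo-epigallocatechin 3-O-gallate-(4β→6)-gallocatechin | O=C(O[C@@H]1[C@@H](c2c(OCc3ccccc3)c(Br)c3c(c2OCc2ccccc2)C[C@H](OCc2ccccc2)[C@@H](c2cc(OCc4ccccc4)c(OCc4ccccc4)c(OCc4ccccc4)c2)O3)c2c(OCc3ccccc3)cc(OCc3ccccc3)c(Br)c2O[C@@H]1c1cc(OCc2ccccc2)c(OCc2ccccc2)c(OCc2ccccc2)c1)c1cc(OCc2ccccc2)c(OCc2ccccc2)c(OCc2ccccc2)c1 | intermediate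
22 | epigallocatechin 3-O-gallate-(4β→6)-gallocatechin | O=C(O[C@@H]1[C@@H](c2c(O)cc3c(c2O)C[C@H](O)[C@@H](c2cc(O)c(O)c(O)c2)O3)c2c(O)cc(O)cc2O[C@@H]1c1cc(O)c(O)c(O)c1)c1cc(O)c(O)c(O)c1 | target

**Step count and risks**
Total steps: 13. Longest linear sequence: 9 (steps 1–7, 12, 13).

Steps most likely to fail:

1. Step 4. The chiral cation may discriminate the aldehyde faces poorly, the fluoride relay may stall through protonation or silyl transfer, or retro-aldol and dehydration may compete with ring closure. The fallback uses known chemistry, sets out from aldehyde 7 and returns to the route at 11. Aldehyde 7 undergoes a boron-mediated Evans syn-glycolate aldol with commercial (S)-4-benzyl-3-[(benzyloxy)acetyl]oxazolidin-2-one (O=C(COCc1ccccc1)N1[C@@H](Cc2ccccc2)COC1=O; Bu2BOTf, i-Pr2NEt, CH2Cl2, −78 → 0 °C) to give the syn-aldol imide F1, in which the auxiliary should fix the R carbinol centre (the later C2). AlMe3 and MeNH(OMe)·HCl convert it into the Weinreb amide F2 with recovery of the auxiliary, and TESOTf with 2,6-lutidine gives the triethylsilyl ether F3. Aryllithium 4 (made from 2 as in step 2) adds to F3 to give the β-silyloxy 2-fluoroaryl ketone F4. Tetrabutylammonium fluoride in THF then frees the alkoxide, which closes ring C by the same SNAr to give cis-chromanone 10, and DBU epimerises C3 to give 11.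

2. Step 12. The electrophile may alkylate C6 of another molecule of 20 or of 21 instead of the hindered C6 of 14, giving oligomers and poor conversion. The fallback replaces statistical control by complete blocking; it sets out from 18 and returns at 22. Compound 18 is brominated twice (NBS, 2.1 equiv) to give the 6,8-dibromide F5, which DDQ and 2-ethoxyethanol convert into the 4β-(2-ethoxyethoxy) dibromide F6. F6 (1.3 equiv) has no free ring A position and is coupled with 14 under TMSOTf to give the tribromo dimer F7, which is hydrogenolysed as in step 13 to give 22.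

3. Step 2. Lithiation may occur between the two benzyloxy groups or at a benzylic CH2 instead of next to fluorine, or 4 may lose LiF to an aryne if the temperature rises. The fallback sets out from 2 and returns at 5. Compound 2 is acylated in a Friedel–Crafts reaction with benzyloxyacetic acid (OC(=O)COCc1ccccc1), trifluoroacetic anhydride and catalytic H3PO4 in MeCN at 0 → 23 °C. Here sterics, not acidity, should direct the acyl group para to one benzyloxy group and ortho to fluorine, to give 5 directly; no new compound arises (F0).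

**Further compounds**
F1 | step 4 | (S)-4-benzyl-3-[(2S,3R)-2-(benzyloxy)-3-hydroxy-3-[3,4,5-tris(benzyloxy)phenyl]propanoyl]oxazolidin-2-one | O=C([C@@H](OCc1ccccc1)[C@H](O)c1cc(OCc2ccccc2)c(OCc2ccccc2)c(OCc2ccccc2)c1)N1[C@@H](Cc2ccccc2)COC1=O
F2 | step 4 | (2S,3R)-2-(benzyloxy)-3-hydroxy-N-methoxy-N-methyl-3-[3,4,5-tris(benzyloxy)phenyl]propanamide | CON(C)C(=O)[C@@H](OCc1ccccc1)[C@H](O)c1cc(OCc2ccccc2)c(OCc2ccccc2)c(OCc2ccccc2)c1
F3 | step 4 | (2S,3R)-2-(benzyloxy)-N-methoxy-N-methyl-3-[(triethylsilyl)oxy]-3-[3,4,5-tris(benzyloxy)phenyl]propanamide | CON(C)C(=O)[C@@H](OCc1ccccc1)[C@H](O[Si](CC)(CC)CC)c1cc(OCc2ccccc2)c(OCc2ccccc2)c(OCc2ccccc2)c1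
F4 | step 4 | (2S,3R)-2-(benzyloxy)-1-[2,4-bis(benzyloxy)-6-fluorophenyl]-3-[(triethylsilyl)oxy]-3-[3,4,5-tris(benzyloxy)phenyl]propan-1-one | O=C([C@@H](OCc1ccccc1)[C@H](O[Si](CC)(CC)CC)c1cc(OCc2ccccc2)c(OCc2ccccc2)c(OCc2ccccc2)c1)c1c(F)cc(OCc2ccccc2)cc1OCc1ccccc1
F5 | step 12 | 6,8-dibromo-octa-O-benzyl-EGCG (2R,3R) | O=C(O[C@@H]1Cc2c(OCc3ccccc3)c(Br)c(OCc3ccccc3)c(Br)c2O[C@@H]1c1cc(OCc2ccccc2)c(OCc2ccccc2)c(OCc2ccccc2)c1)c1cc(OCc2ccccc2)c(OCc2ccccc2)c(OCc2ccccc2)c1
F6 | step 12 | 6,8-dibromo-4β-(2-ethoxyethoxy)-octa-O-benzyl-EGCG | O=C(O[C@@H]1[C@@H](OCCOCC)c2c(OCc3ccccc3)c(Br)c(OCc3ccccc3)c(Br)c2O[C@@H]1c1cc(OCc2ccccc2)c(OCc2ccccc2)c(OCc2ccccc2)c1)c1cc(OCc2ccccc2)c(OCc2ccccc2)c(OCc2ccccc2)c1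
F7 | step 12 | tetradeca-O-benzyl-6,8,8'-tribromo-epigallocatechin 3-O-gallate-(4β→6)-gallocatechin | O=C(O[C@@H]1[C@@H](c2c(OCc3ccccc3)c(Br)c3c(c2OCc2ccccc2)C[C@H](OCc2ccccc2)[C@@H](c2cc(OCc4ccccc4)c(OCc4ccccc4)c(OCc4ccccc4)c2)O3)c2c(OCc3ccccc3)c(Br)c(OCc3ccccc3)c(Br)c2O[C@@H]1c1cc(OCc2ccccc2)c(OCc2ccccc2)c(OCc2ccccc2)c1)c1cc(OCc2ccccc2)c(OCc2ccccc2)c(OCc2ccccc2)c1
F0 | step 2 | none | none
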